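## The problem

The target (27) is a C20 bromochloro diterpenoid built on a 7-oxabicyclo[2.2.1]heptane: a cyclohexane (C1–C6) bridged 1,4 by O7. C1 is a methyl-bearing bridgehead, C2 carries an endo 3-hydroxy-3-methylpent-4-enyl arm, C3 is an all-carbon quaternary centre (endo methyl, exo 3-bromo-4-chloro-4-methylpentyl chain) and C4 is the bridgehead methine. Four contiguous stereocentres (1S,2S,3S,4R) sit on the bicycle. Two more, the (S)-tertiary allylic carbinol and the (S)-secondary bromide, lie out on freely rotating chains. C3 and C4 are neighbours and can be set together; once they exist the bridge fixes C1 and biases C2, whereas the two remote centres each need a reagent to set them. Three groups restrict the order of events: the tertiary allylic alcohol ionises in acid, the vicinal secondary bromide/tertiary chloride is lost to base and to zinc or low-valent metals, and a carbonyl at C2 turns O7 into a β-leaving group. The feature that opens the route is that C1 is a ketone-level carbon (bonded to O7, methyl, C6 and C2) inside an oxolane (O7, C1, C6, C5, C4) that maps onto 4-oxopentanal (4). Ionised to the oxocarbenium C1=O7+, it can accept an aldehyde-derived nucleophile at C2, so the C1–C2 bond closes the carbocycle on a pre-formed oxolane. C3 with its methyl and its prenyl-terminated chain maps onto geraniol (1).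

## Retrosynthesis

**Halogens (27 → 26 → 25 → 24 → 23).** The C–Cl and C–Br bonds are cut first, back to the prenyl alkene of 23, after the silyl ether of 26 is taken off. The dihalide has to come last because it would not survive the ylide, palladium, alkoxide and zinc chemistry that builds the C2 arm. Direct bromochlorination of the alkene would be one step but gives no control over a C–Br centre this far from the core. The longer path gives reagent control: a fructose-derived dioxirane should give the (R)-epoxide 24, bromide should open it with inversion to the (S)-bromohydrin 25, and the tertiary hydroxyl should be exchanged for chloride through a bromonium ion, which keeps bromine on its carbon (26). The forward steps must epoxidise the trisubstituted alkene and not the vinyl group, and the carbinol must be masked (23) while the other tertiary alcohol is chlorinated.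

**Carbinol (23 → 22 → 21 → 20 → 19).** The tertiary allylic alcohol 22 is traced to the 2,3-epoxy iodide 21, the epoxy alcohol 20 and the primary Z-allylic alcohol 19. Addition of a vinyl metal to a methyl ketone would be shorter but offers no control at a centre this remote. Asymmetric epoxidation of an allylic alcohol is reagent-controlled, and the reductive opening never breaks the C–O bond of the future carbinol. The precursor 19 has no stereocentre on the arm.

**Arm carbon chain (19 → 14 + 17; 14 → 13; 17 → 15).** The bond between the second arm methylene and the alkene carbon is cut as a B-alkyl Suzuki–Miyaura coupling of the borane from vinyl compound 14 with (Z)-3-iodobut-2-en-1-ol (17), which comes in one step from but-2-yn-1-ol (15). The vinyl group of 14 comes from aldehyde 13 by methylenation. The alternative, displacement at a CH2–X group on C2, would be an SN2 reaction next to a carbon flanked by two quaternary centres. Olefination at the carbonyl and coupling at a remote primary borane avoid that. What remains at C2 in 13 is a formyl group.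

**Key disconnection (13 → 10).** The C1–C2 bond is cut. In the forward sense the tertiary methyl ketal of 10 is ionised to the oxocarbenium ion and the enamine of the tethered aldehyde attacks it through C2. This removes the carbocycle and leaves a monocyclic oxolane with only C3 and C4 as stereocentres. Cutting C3–C4 or C2–C3 instead would form the quaternary carbon in the ring closure, whereas here it is complete beforehand. The forward reaction must form a strained bicycle and place the formyl group endo.

**Adjusting 10 (10 → 9 → 7 → 6).** The aldehyde carbon and C2 are the vinyl group of 7, reached through alcohol 9 by hydroboration and oxidation. The cyclic methyl ketal 7 is the γ-hydroxy ketone 6 closed in methanol. It protects ketone and alcohol together and is the latent cation.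

**Quaternary centre (6 → 3 + 4; 3 → 1 + 2).** The C3–C4 bond is cut between geranyl pinacolboronate 3 and the aldehyde of 4-oxopentanal (4). A closed six-membered transition state joins a C10 and a C5 fragment at the quaternary carbon and sets C3 and C4 in one event. The E geometry of 3 gives the required relative configuration and a chiral phosphoric acid the absolute one. Boronate 3 comes from geraniol (1) and bis(pinacolato)diboron (2). The forward reaction must distinguish aldehyde from ketone, which a pinacol allylboronate does.

## Roads not taken

**Alternative 1: anodic decarboxylation to a transannularly trapped cation.** The cut is O7–C1. The bicyclic ester A1 would arise when the C1 carboxylate of hydroxy acid A2 is oxidised at a carbon anode (non-Kolbe, Hofer–Moest) to the tertiary C1 cation, which the C4 hydroxyl captures across the ring.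
- Merits: C1 needs no defined configuration in A2, the ether closure is irreversible, and there is no enolisable carbonyl beside the oxa bridge. In that respect it is safer than the chosen plan, whose product 13 can epimerise at C2 and can in principle open by β-elimination.
- Weak points: A2 is hardly simpler than the target core. It is a cyclohexane with C2, C3 and C4 set and both quaternary carbons in place, so the hard C–C bonds fall to other chemistry. The cation can lose a proton, and capture needs a boat with the hydroxyl axial. The vinyl group and silyl ether must also tolerate the anode.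
- Comparison: the chosen plan sets C3 and C4 in one intermolecular step from two commercial fragments and uses the ketone level of C1 to form a C–C bond.

**Alternative 2: epoxy-olefin bicyclisation.** The cuts are C2–C3 and O7–C1. A methylaluminium chloride Lewis acid would open the cis-epoxide of A4 at its tertiary carbon under attack by the trisubstituted alkene, and the epoxide oxygen would trap the resulting C1 cation to give acetate A3.
- Merits: it is the shortest route on paper, with two bonds, both rings and all four core stereocentres from an acyclic precursor with one stereogenic epoxide. If it worked it would reach the stage of 13 in fewer steps than the chosen plan.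
- Weak points: A4 needs a farnesyl chain with two Z double bonds and a site- and enantioselective epoxidation of the central alkene among three trisubstituted alkenes, with no directing group in reach. The folding must be boat-like. Hydride shift to a ketone, proton loss and attack by the terminal alkene are the usual competitors. C2 is correct only if the bond formation is concerted.
- Comparison: the chosen plan is longer, and its ring closure is also new. Against that it draws C3 and C4 from a closed transition state with a catalytic controller and commercial geraniol.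

**Alternative 3: acetal oxocarbenium closed by an aldehyde enol silane.** The cut is C3–C4. A silyl triflate would ionise the 2-methoxyoxolane of A6 to the C4 oxocarbenium ion, and the tethered trisubstituted silyl enol ether would attack through C3 to give aldehyde A5.
- Merits: the bond-forming event is the best precedented of the cation–enol closures and is driven by a silicon–oxygen bond. The formyl group of A5 sits on a quaternary carbon, so it can neither epimerise nor trigger β-elimination. On both counts it is ahead of the chosen key step.
- Weak points: the quaternary C3 is created in the closure and depends on enol ether geometry and facial approach. The tertiary ether centre C1 and C2 must already be correct in A6, which is the harder stereochemical task. The whole haloalkyl chain must then be grown from a neopentyl aldehyde, in addition to the C2 arm.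
- Comparison: the chosen plan brings C3 with its chain from geraniol, and its closure creates only the C2 methine, which can be equilibrated or corrected.

Key step: step 6

Assumption: the sense of induction in step 2 is taken from allyl- and crotylboration of simple aldehydes, where the (R)-phosphoric acid leads to Re-face addition; the route needs Si-face addition and therefore uses the (S)-acid.

## Route

Step 1
Reactants: 1 geraniol; 2 bis(pinacolato)diboron
Product: 3 geranyl pinacolboronate, 2-[(2E)-3,7-dimethylocta-2,6-dien-1-yl]-4,4,5,5-tetramethyl-1,3,2-dioxaborolane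
Conditions: Pd(MeCN)4(BF4)2 (5 mol%), DMSO/MeOH, 40 °C
Reagents that add atoms: none
Why: Palladium-catalysed borylation of an allylic alcohol through a π-allyl intermediate; boron goes to the unsubstituted terminus and the E geometry is kept, so the stereodefined γ,γ-disubstituted allylboronate should be available in one step.

Step 2
Reactants: 3 geranyl pinacolboronate; 4 4-oxopentanal
Product: 6 (5R,6S)-6-ethenyl-5-hydroxy-6,10-dimethylundec-9-en-2-one, via pinacol borate ester 5 (not isolated)
Conditions: (S)-3,3′-bis(2,4,6-triisopropylphenyl)-1,1′-binaphthyl-2,2′-diyl hydrogen phosphate (5 mol%), 4 Å MS, toluene, −30 → 0 °C; then aq. NaHCO3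
Reagents that add atoms: none
Why: Chiral phosphoric acid-catalysed allylboration through a closed chair (Zimmerman–Traxler) transition state; the E chain of 3 sits equatorial and ends anti to the hydroxyl, which fixes the quaternary carbon relative to the carbinol, while the acid selects the Si face of the aldehyde. The ketone is not attacked by a pinacol allylboronate at this temperature.

Step 3
Reactants: 6 (5R,6S)-6-ethenyl-5-hydroxy-6,10-dimethylundec-9-en-2-one
Product: 7 (5R)-5-[(3S)-3,7-dimethylocta-1,6-dien-3-yl]-2-methoxy-2-methyloxolane (both epimers at the ketal carbon)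
Conditions: MeOH, PPTS (cat.), 4 Å MS, rt
Reagents that add atoms: methanol, CO
Why: Acid-catalysed cyclic ketalisation; the γ-hydroxy ketone closes to the five-membered hemiketal and exchanges OH for OMe in methanol. The ketal centre forms as both epimers, which does not matter because it becomes planar in step 6.

Step 4
Reactants: 7 (5R)-5-[(3S)-3,7-dimethylocta-1,6-dien-3-yl]-2-methoxy-2-methyloxolane
Product: 9 (3S)-3,7-dimethyl-3-[(2R)-5-methoxy-5-methyloxolan-2-yl]oct-6-en-1-ol, via B-alkyl-9-BBN adduct 8 (not isolated)
Conditions: 9-BBN, THF, 0 °C → rt; then NaOH, H2O2, 0 °C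
Reagents that add atoms: hydrogen peroxide, OO
Why: Anti-Markovnikov hydroboration–oxidation; 9-BBN adds to the monosubstituted vinyl group far faster than to the trisubstituted prenyl alkene, and the basic oxidation leaves the ketal intact.

Step 5
Reactants: 9 (3S)-3,7-dimethyl-3-[(2R)-5-methoxy-5-methyloxolan-2-yl]oct-6-en-1-ol
Product: 10 (3S)-3,7-dimethyl-3-[(2R)-5-methoxy-5-methyloxolan-2-yl]oct-6-enal
Conditions: (n-Pr4N)RuO4 (5 mol%), NMO, 4 Å MS, CH2Cl2, rt
Reagents that add atoms: none
Why: Ley–Griffith oxidation under neutral conditions, chosen because the tertiary methyl ketal would not tolerate an acidic oxidant; the aldehyde has no α-stereocentre to lose.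

Step 6
Reactants: 10 (3S)-3,7-dimethyl-3-[(2R)-5-methoxy-5-methyloxolan-2-yl]oct-6-enal
Product: 13 (1S,2S,3S,4R)-1,3-dimethyl-3-(4-methylpent-3-en-1-yl)-7-oxabicyclo[2.2.1]heptane-2-carbaldehyde (formyl endo, C3 methyl endo, C3 chain exo), via pyrrolidine enamine 11 (not isolated), via bicyclic iminium acetate 12 (not isolated)
Conditions: pyrrolidine (1.2 equiv), AcOH (3 equiv), 4 Å MS, MeCN, 0 → 40 °C; then aq. NaOAc, rt
Reagents that add atoms: none
Why: Proposed new method: pyrrolidine condenses with the aldehyde to the E-enamine 11 while acetic acid ionises the tertiary methyl ketal to the oxolanylium ion C1=O7+ (the sieves take up water and methanol and so pull both equilibria forward); the enamine carbon C2 adds to C1 to give iminium 12, which water hydrolyses to 13. The closest known reaction types are Mukaiyama-type and enamine additions to ketal-derived oxocarbenium ions, amine-catalysed α-alkylation of aldehydes by stabilised carbocations and amine-catalysed enolexo aldol cyclisations, none of which has been used to close a 7-oxanorbornane. The ring that closes is the six-membered carbocycle C1–C2–C3–C4–C5–C6, in a 6-(enolexo)-exo-trig mode with respect to the C1=O7+ bond; because C4 already carries O7 the same bond completes the second oxolane C1–C2–C3–C4–O7, with the geometry known from the π-route to norbornyl cations. C1 is set by the tether: C2 hangs from C3 on C4 and can reach only the face of the cation cis to the C4–C3 bond, so (4R) becomes (1S) without alternative. C2 is set by the sector that the aminomethylidene terminus takes in the transition state: the exo sector is flanked by the C1 methyl, the exo C3 chain and the positively charged O7, the endo sector only by the C3 methyl and C6H2, so the endo iminium (formyl endo, anti to the chain) is expected to prevail. The C2 epimers can also interconvert through the bicyclic enamine in the amine/acid buffer, and protonation of that enamine from the open exo face again leads to the endo aldehyde. The step needs the enamine, not the prenyl alkene, to capture the cation, which is secured by ring size (six against seven or eight) and by the much higher nucleophilicity of the enamine.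

Step 7
Reactants: 13 (1S,2S,3S,4R)-1,3-dimethyl-3-(4-methylpent-3-en-1-yl)-7-oxabicyclo[2.2.1]heptane-2-carbaldehyde
Product: 14 (1S,2S,3S,4R)-2-ethenyl-1,3-dimethyl-3-(4-methylpent-3-en-1-yl)-7-oxabicyclo[2.2.1]heptane
Conditions: Ph3PCH3Br, KN(SiMe3)2, THF, −78 → 0 °C
Reagents that add atoms: methyltriphenylphosphonium bromide, C[P+](c1ccccc1)(c1ccccc1)c1ccccc1.[Br-]
Why: Wittig methylenation; addition of the non-stabilised ylide to the aldehyde is faster than α-deprotonation at low temperature, so C2 should not epimerise and the oxa bridge should not open.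

Step 8
Reactants: 15 but-2-yn-1-ol
Product: 17 (2Z)-3-iodobut-2-en-1-ol, via cyclic alkenylalanate 16 (not isolated)
Conditions: NaAlH2(OCH2CH2OMe)2, THF, 0 °C → rt; then I2, −78 °C → rt
Reagents that add atoms: iodine, II
Why: Hydroxyl-directed trans-hydroalumination of the propargylic alcohol places aluminium on C3 in a five-membered alanate; iodinolysis with retention gives the Z-iodide, iodine cis to CH2OH.

Step 9
Reactants: 14 (1S,2S,3S,4R)-2-ethenyl-1,3-dimethyl-3-(4-methylpent-3-en-1-yl)-7-oxabicyclo[2.2.1]heptane; 17 (2Z)-3-iodobut-2-en-1-ol
Product: 19 (2Z)-5-[(1S,2S,3S,4R)-1,3-dimethyl-3-(4-methylpent-3-en-1-yl)-7-oxabicyclo[2.2.1]heptan-2-yl]-3-methylpent-2-en-1-ol, via B-alkyl-9-BBN adduct 18 (not isolated)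
Conditions: 9-BBN, THF, rt → 50 °C; then 17, Pd(dppf)Cl2 (5 mol%), AsPh3, Cs2CO3, DMF/H2O, rt
Reagents that add atoms: none
Why: Hydroboration followed by B-alkyl Suzuki–Miyaura coupling; 9-BBN again selects the vinyl group over the prenyl alkene, the primary γ-branched alkylborane transmetalates readily, and coupling retains the geometry of the alkenyl iodide, so the new chain ends cis to CH2OH.

Step 10
Reactants: 19 (2Z)-5-[(1S,2S,3S,4R)-1,3-dimethyl-3-(4-methylpent-3-en-1-yl)-7-oxabicyclo[2.2.1]heptan-2-yl]-3-methylpent-2-en-1-ol
Product: 20 [(2R,3S)-3-{2-[(1S,2S,3S,4R)-1,3-dimethyl-3-(4-methylpent-3-en-1-yl)-7-oxabicyclo[2.2.1]heptan-2-yl]ethyl}-3-methyloxiran-2-yl]methanol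
Conditions: Ti(OiPr)4, D-(−)-diethyl tartrate, t-BuOOH, 4 Å MS, CH2Cl2, −20 °C
Reagents that add atoms: tert-butyl hydroperoxide, CC(C)(C)OO
Why: Sharpless asymmetric epoxidation; only the allylic alcohol is epoxidised, and for this nerol-type Z-alkene the D-(−)-tartrate directs oxygen to the face that gives the (2R,3S)-epoxide. C3 of the oxirane is the future carbinol carbon and is set by reagent control, independent of the distant core.

Step 11
Reactants: 20 [(2R,3S)-3-{2-[(1S,2S,3S,4R)-1,3-dimethyl-3-(4-methylpent-3-en-1-yl)-7-oxabicyclo[2.2.1]heptan-2-yl]ethyl}-3-methyloxiran-2-yl]methanol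
Product: 21 (2S,3S)-3-{2-[(1S,2S,3S,4R)-1,3-dimethyl-3-(4-methylpent-3-en-1-yl)-7-oxabicyclo[2.2.1]heptan-2-yl]ethyl}-2-(iodomethyl)-3-methyloxirane
Conditions: I2, PPh3, imidazole, CH2Cl2, 0 °C
Reagents that add atoms: iodine, II
Why: Appel-type iodination of the primary alcohol (Garegg–Samuelsson conditions); the epoxide and its two centres are untouched, the change of the C2 descriptor being only a change of priorities.

Step 12
Reactants: 21 (2S,3S)-3-{2-[(1S,2S,3S,4R)-1,3-dimethyl-3-(4-methylpent-3-en-1-yl)-7-oxabicyclo[2.2.1]heptan-2-yl]ethyl}-2-(iodomethyl)-3-methyloxirane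
Product: 22 (3S)-5-[(1S,2S,3S,4R)-1,3-dimethyl-3-(4-methylpent-3-en-1-yl)-7-oxabicyclo[2.2.1]heptan-2-yl]-3-methylpent-1-en-3-ol
Conditions: Zn dust, EtOH, reflux; then aq. NH4Cl
Reagents that add atoms: none
Why: Reductive opening of a 2,3-epoxy iodide; zinc inserts into the C–I bond and β-elimination of the epoxide oxygen gives the transposed tertiary allylic alcohol. The C–O bond of the carbinol is never broken, so its (S) configuration is that set in step 10.

Step 13
Reactants: 22 (3S)-5-[(1S,2S,3S,4R)-1,3-dimethyl-3-(4-methylpent-3-en-1-yl)-7-oxabicyclo[2.2.1]heptan-2-yl]-3-methylpent-1-en-3-ol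
Product: 23 triethylsilyl ether of 22
Conditions: Et3SiOTf, 2,6-lutidine, CH2Cl2, −78 °C
Reagents that add atoms: triethylsilyl trifluoromethanesulfonate, CC[Si](CC)(CC)OS(=O)(=O)C(F)(F)F
Why: Silylation of the tertiary alcohol; the protection is needed because step 16 would otherwise also chlorinate this easily ionised allylic alcohol.

Step 14
Reactants: 23 triethylsilyl ether of 22
Product: 24 triethylsilyl ether of (3S)-5-[(1S,2S,3S,4R)-3-{2-[(2R)-3,3-dimethyloxiran-2-yl]ethyl}-1,3-dimethyl-7-oxabicyclo[2.2.1]heptan-2-yl]-3-methylpent-1-en-3-ol
Conditions: 1,2:4,5-di-O-isopropylidene-β-D-erythro-2,3-hexodiulo-2,6-pyranose (Shi ketone, 30 mol%), KHSO5 (as 2KHSO5·KHSO4·K2SO4), K2CO3, Bu4NHSO4, MeCN/CH2(OMe)2/aq. Na2B4O7, 0 °C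
Reagents that add atoms: potassium peroxymonosulfate, [K+].[O-]S(=O)(=O)OO
Why: Shi asymmetric epoxidation by the chiral dioxirane through a spiro transition state; the electron-rich trisubstituted alkene reacts much faster than the monosubstituted vinyl group, and the D-fructose-derived ketone should give the (R) configuration at the secondary epoxide carbon.

Step 15
Reactants: 24 triethylsilyl ether of (3S)-5-[(1S,2S,3S,4R)-3-{2-[(2R)-3,3-dimethyloxiran-2-yl]ethyl}-1,3-dimethyl-7-oxabicyclo[2.2.1]heptan-2-yl]-3-methylpent-1-en-3-ol
Product: 25 triethylsilyl ether of (3S)-5-[(1S,2S,3S,4R)-3-[(3S)-3-bromo-4-hydroxy-4-methylpentyl]-1,3-dimethyl-7-oxabicyclo[2.2.1]heptan-2-yl]-3-methylpent-1-en-3-ol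
Conditions: Li2NiBr4, THF, 0 °C → rt
Reagents that add atoms: dilithium tetrabromonickelate, [Li+].[Li+].[Ni+2].[Br-].[Br-].[Br-].[Br-]
Why: SN2 opening of the epoxide by soft bromide at the less substituted carbon with inversion, (R)-epoxide to (S)-bromide. Any regioisomeric bromohydrin passes through the same bromonium ion in step 16 and so leads to the same product.

Step 16
Reactants: 25 triethylsilyl ether of (3S)-5-[(1S,2S,3S,4R)-3-[(3S)-3-bromo-4-hydroxy-4-methylpentyl]-1,3-dimethyl-7-oxabicyclo[2.2.1]heptan-2-yl]-3-methylpent-1-en-3-ol
Product: 26 triethylsilyl ether of 27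
Conditions: 1-chloro-N,N,2-trimethylprop-1-en-1-amine (Ghosez's reagent), CH2Cl2, 0 °C → rt
Reagents that add atoms: 1-chloro-N,N,2-trimethylprop-1-en-1-amine, CC(C)=C(Cl)N(C)C
Why: Neutral deoxychlorination of a tertiary alcohol; the activated oxygen leaves with anchimeric assistance from the vicinal bromine, and chloride opens the bromonium ion at the tertiary carbon (Markovnikov). Bromine never leaves the secondary carbon, so its (S) configuration is retained.

Step 17
Reactants: 26 triethylsilyl ether of 27
Product: 27 (3S)-5-[(1S,2S,3S,4R)-3-[(3S)-3-bromo-4-chloro-4-methylpentyl]-1,3-dimethyl-7-oxabicyclo[2.2.1]heptan-2-yl]-3-methylpent-1-en-3-ol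
Conditions: HF·pyridine, pyridine/THF, 0 °C
Reagents that add atoms: none
Why: Fluoride-driven cleavage of the triethylsilyl ether at silicon; it needs neither the strong acid that would ionise the tertiary allylic alcohol nor the base that would eliminate HBr or HCl from the vicinal dihalide.

## Compound list

1 | geraniol, (2E)-3,7-dimethylocta-2,6-dien-1-ol | OC/C=C(C)/CCC=C(C)C | starting material
2 | bis(pinacolato)diboron | CC1(C)OB(OC1(C)C)B1OC(C)(C)C(C)(C)O1 | starting material
3 | geranyl pinacolboronate, 2-[(2E)-3,7-dimethylocta-2,6-dien-1-yl]-4,4,5,5-tetramethyl-1,3,2-dioxaborolane | CC(C)=CCC/C(C)=C/CB1OC(C)(C)C(C)(C)O1 | intermediate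
4 | 4-oxopentanal | CC(=O)CCC=O | starting material
5 | pinacol borate ester of 6 (O-boryl at C5) | C=C[C@](C)(CCC=C(C)C)[C@H](OB1OC(C)(C)C(C)(C)O1)CCC(C)=O | intermediate
6 | (5R,6S)-6-ethenyl-5-hydroxy-6,10-dimethylundec-9-en-2-one | C=C[C@](C)(CCC=C(C)C)[C@H](O)CCC(C)=O | intermediate
7 | (5R)-5-[(3S)-3,7-dimethylocta-1,6-dien-3-yl]-2-methoxy-2-methyloxolane, both ketal epimers | C=C[C@](C)(CCC=C(C)C)[C@H]1CCC(C)(OC)O1 | intermediate
8 | B-alkyl-9-BBN adduct of 7 (boron on the terminal carbon of the former vinyl group) | B1(C2CCCC1CCC2)CC[C@](C)(CCC=C(C)C)[C@H]1CCC(C)(OC)O1 | intermediate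
9 | (3S)-3,7-dimethyl-3-[(2R)-5-methoxy-5-methyloxolan-2-yl]oct-6-en-1-ol, both ketal epimers | OCC[C@](C)(CCC=C(C)C)[C@H]1CCC(C)(OC)O1 | intermediate
10 | (3S)-3,7-dimethyl-3-[(2R)-5-methoxy-5-methyloxolan-2-yl]oct-6-enal, both ketal epimers | O=CC[C@](C)(CCC=C(C)C)[C@H]1CCC(C)(OC)O1 | intermediate
11 | (E)-pyrrolidine enamine of 10 | C1CCN(C1)/C=C/[C@](C)(CCC=C(C)C)[C@H]1CCC(C)(OC)O1 | intermediate
12 | pyrrolidinium-ylidene (iminium) acetate of 13, formyl carbon as C=N+ | CC(=O)[O-].C(=[N+]1CCCC1)[C@H]1[C@](C)(CCC=C(C)C)[C@H]2CC[C@]1(C)O2 | intermediate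
13 | (1S,2S,3S,4R)-1,3-dimethyl-3-(4-methylpent-3-en-1-yl)-7-oxabicyclo[2.2.1]heptane-2-carbaldehyde | O=C[C@H]1[C@](C)(CCC=C(C)C)[C@H]2CC[C@]1(C)O2 | intermediate
14 | (1S,2S,3S,4R)-2-ethenyl-1,3-dimethyl-3-(4-methylpent-3-en-1-yl)-7-oxabicyclo[2.2.1]heptane | C=C[C@H]1[C@](C)(CCC=C(C)C)[C@H]2CC[C@]1(C)O2 | intermediate
15 | but-2-yn-1-ol | CC#CCO | starting material
16 | cyclic alkenylalanate, sodium 2,2-bis(2-methoxyethoxy)-3-methyl-2,5-dihydro-1,2-oxaluminol-2-uide | [Na+].CC1=CCO[Al-]1(OCCOC)OCCOC | intermediate
17 | (2Z)-3-iodobut-2-en-1-ol | C/C(I)=C/CO | intermediate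
18 | B-alkyl-9-BBN adduct of 14 (boron on the terminal carbon of the former vinyl group) | B1(C2CCCC1CCC2)CC[C@H]1[C@](C)(CCC=C(C)C)[C@H]2CC[C@]1(C)O2 | intermediate
19 | (2Z)-5-[(1S,2S,3S,4R)-1,3-dimethyl-3-(4-methylpent-3-en-1-yl)-7-oxabicyclo[2.2.1]heptan-2-yl]-3-methylpent-2-en-1-ol | OC/C=C(C)\CC[C@H]1[C@](C)(CCC=C(C)C)[C@H]2CC[C@]1(C)O2 | intermediate
20 | [(2R,3S)-3-{2-[(1S,2S,3S,4R)-1,3-dimethyl-3-(4-methylpent-3-en-1-yl)-7-oxabicyclo[2.2.1]heptan-2-yl]ethyl}-3-methyloxiran-2-yl]methanol | OC[C@H]1O[C@@]1(C)CC[C@H]1[C@](C)(CCC=C(C)C)[C@H]2CC[C@]1(C)O2 | intermediate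
21 | (2S,3S)-3-{2-[(1S,2S,3S,4R)-1,3-dimethyl-3-(4-methylpent-3-en-1-yl)-7-oxabicyclo[2.2.1]heptan-2-yl]ethyl}-2-(iodomethyl)-3-methyloxirane | IC[C@H]1O[C@@]1(C)CC[C@H]1[C@](C)(CCC=C(C)C)[C@H]2CC[C@]1(C)O2 | intermediate
22 | (3S)-5-[(1S,2S,3S,4R)-1,3-dimethyl-3-(4-methylpent-3-en-1-yl)-7-oxabicyclo[2.2.1]heptan-2-yl]-3-methylpent-1-en-3-ol | C=C[C@@](C)(O)CC[C@H]1[C@](C)(CCC=C(C)C)[C@H]2CC[C@]1(C)O2 | intermediate
23 | triethylsilyl ether of 22 | C=C[C@@](C)(O[Si](CC)(CC)CC)CC[C@H]1[C@](C)(CCC=C(C)C)[C@H]2CC[C@]1(C)O2 | intermediate
24 | triethylsilyl ether of (3S)-5-[(1S,2S,3S,4R)-3-{2-[(2R)-3,3-dimethyloxiran-2-yl]ethyl}-1,3-dimethyl-7-oxabicyclo[2.2.1]heptan-2-yl]-3-methylpent-1-en-3-ol | C=C[C@@](C)(O[Si](CC)(CC)CC)CC[C@H]1[C@](C)(CC[C@H]3OC3(C)C)[C@H]2CC[C@]1(C)O2 | intermediate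
25 | triethylsilyl ether of (3S)-5-[(1S,2S,3S,4R)-3-[(3S)-3-bromo-4-hydroxy-4-methylpentyl]-1,3-dimethyl-7-oxabicyclo[2.2.1]heptan-2-yl]-3-methylpent-1-en-3-ol | C=C[C@@](C)(O[Si](CC)(CC)CC)CC[C@H]1[C@](C)(CC[C@H](Br)C(C)(C)O)[C@H]2CC[C@]1(C)O2 | intermediate
26 | triethylsilyl ether of 27 | C=C[C@@](C)(O[Si](CC)(CC)CC)CC[C@H]1[C@](C)(CC[C@H](Br)C(C)(C)Cl)[C@H]2CC[C@]1(C)O2 | intermediate
27 | (3S)-5-[(1S,2S,3S,4R)-3-[(3S)-3-bromo-4-chloro-4-methylpentyl]-1,3-dimethyl-7-oxabicyclo[2.2.1]heptan-2-yl]-3-methylpent-1-en-3-ol | C=C[C@@](C)(O)CC[C@H]1[C@](C)(CC[C@H](Br)C(C)(C)Cl)[C@H]2CC[C@]1(C)O2 | target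

## Step count and least certain steps

Total: 17 steps. Longest linear sequence: 16 steps (steps 1–7 and 9–17, from geraniol); step 8 is a one-step branch.

**Step 6 (key step).** Three processes can defeat it.
- Reversal: the bicycle is strained and iminium 12 can fragment back to the oxocarbenium/enamine pair, so the equilibrium may not lie on the closed side unless methanol is removed.
- Failure of the two partners to coexist: the acid that ionises the ketal also C-protonates the enamine, and the cation can lose a proton to a cyclic enol ether.
- Loss of control at C2, or opening of the oxa bridge by β-elimination through the enamine of the product.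

The fallback uses known chemistry and sets out from 10. The aldehyde is converted (t-BuMe2SiCl, DBU, CH2Cl2, 40 °C) into the tert-butyldimethylsilyl enol ether F1. F1 is closed by an intramolecular Mukaiyama-type addition to the ketal-derived oxocarbenium ion (Me3SiOTf cat., 2,6-di-tert-butyl-4-methylpyridine, CH2Cl2, −78 °C), which gives aldehyde 13, where the route is rejoined. This variant is driven by formation of a silicon–oxygen bond, runs under kinetic control and contains no amine, so the product cannot epimerise or eliminate.

**Step 2.** The γ,γ-disubstituted boronate is slower than allyl or crotyl reagents, so the uncatalysed background reaction and self-condensation of the keto aldehyde may erode facial selectivity. The relative configuration is safe in either case because it comes from the closed transition state. The fallback replaces catalyst control by an auxiliary on boron and sets out from 1. Palladium-catalysed borylation with B2(OH)4 (Pd(MeCN)4(BF4)2 cat., DMSO/MeOH) gives geranylboronic acid F2. Esterification with diisopropyl L-(+)-tartrate over MgSO4 gives the diisopropyl tartrate geranylboronate F3. Roush allylboration of 4 (4 Å MS, toluene, −78 °C), in which the (R,R)-tartrate directs the allyl unit to the Si face, returns to the route at 6.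

**Step 15.** Bromide needs Lewis-acid activation of the epoxide, which can loosen the transition state. The likely failures are attack at the tertiary carbon and rearrangement of the epoxide to a ketone. The fallback accepts the other regiochemistry and sets out from 24. Markovnikov opening with LiBr/AcOH in THF gives the regioisomeric bromohydrin F4 (tertiary bromide, (R)-secondary alcohol). With Ghosez's reagent the activated secondary oxygen is displaced by the neighbouring bromine with inversion, giving the same bromonium ion as from 25, and chloride opens it at the tertiary carbon. The route is rejoined at 26.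

**Step 16.** The bromonium or tertiary cation may lose a proton (elimination to an allylic bromide), be intercepted by the ether oxygen O7, or transfer bromine to an alkene and scramble the C–Br centre. The fallback reverses the order of halogen introduction and sets out from 24. Opening at the tertiary carbon with TiCl(OiPr)3 (CH2Cl2, −20 °C) gives the chlorohydrin F5 with retention at the secondary carbinol. Appel bromination (PPh3, CBr4, CH2Cl2) then replaces the hydroxyl by bromide with inversion and returns to the route at 26. This substitution takes place next to a fully substituted carbon and is expected to be slow, which is why it is the fallback and not the main route.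

## Further compounds

F1 | step 6 | tert-butyldimethylsilyl enol ether of 10, (3S)-1-[(tert-butyldimethylsilyl)oxy]-3,7-dimethyl-3-[(2R)-5-methoxy-5-methyloxolan-2-yl]octa-1,6-diene (enol ether E/Z and ketal epimers) | CC(C)(C)[Si](C)(C)OC=C[C@](C)(CCC=C(C)C)[C@H]1CCC(C)(OC)O1
F2 | step 2 | geranylboronic acid, [(2E)-3,7-dimethylocta-2,6-dien-1-yl]boronic acid | CC(C)=CCC/C(C)=C/CB(O)O
F3 | step 2 | diisopropyl tartrate geranylboronate, diisopropyl (4R,5R)-2-[(2E)-3,7-dimethylocta-2,6-dien-1-yl]-1,3,2-dioxaborolane-4,5-dicarboxylate | CC(C)OC(=O)[C@@H]1OB(C/C=C(C)/CCC=C(C)C)O[C@H]1C(=O)OC(C)C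
F4 | step 15 | regioisomeric bromohydrin, triethylsilyl ether of (3S)-5-[(1S,2S,3S,4R)-3-[(3R)-4-bromo-3-hydroxy-4-methylpentyl]-1,3-dimethyl-7-oxabicyclo[2.2.1]heptan-2-yl]-3-methylpent-1-en-3-ol | C=C[C@@](C)(O[Si](CC)(CC)CC)CC[C@H]1[C@](C)(CC[C@@H](O)C(C)(C)Br)[C@H]2CC[C@]1(C)O2
F5 | step 16 | chlorohydrin, triethylsilyl ether of (3S)-5-[(1S,2S,3S,4R)-3-[(3R)-4-chloro-3-hydroxy-4-methylpentyl]-1,3-dimethyl-7-oxabicyclo[2.2.1]heptan-2-yl]-3-methylpent-1-en-3-ol | C=C[C@@](C)(O[Si](CC)(CC)CC)CC[C@H]1[C@](C)(CC[C@@H](O)C(C)(C)Cl)[C@H]2CC[C@]1(C)O2
A1 | alternative 1 | 7-oxanorbornane ester: core (1S,2S,3S,4R) with the triethylsilyl-protected C2 arm, endo C3 methyl and exo C3 2-(methoxycarbonyl)ethyl | C=C[C@@](C)(O[Si](CC)(CC)CC)CC[C@H]1[C@](C)(CCC(=O)OC)[C@H]2CC[C@]1(C)O2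
A2 | alternative 1 | hydroxy acid: 4-hydroxy-1-methylcyclohexane-1-carboxylic acid carrying the same C2 arm and C3 substituents as A1 (C1 either epimer) | C=C[C@@](C)(O[Si](CC)(CC)CC)CC[C@H]1[C@](C)(CCC(=O)OC)[C@H](O)CCC1(C)C(O)=O
A3 | alternative 2 | 7-oxanorbornane with endo C2 acetoxymethyl, endo C3 methyl and exo C3 4-methylpent-3-enyl | CC(=O)OC[C@H]1[C@](C)(CCC=C(C)C)[C@H]2CC[C@]1(C)O2
A4 | alternative 2 | (2Z)-3-methyl-5-[(2R,3S)-3-methyl-3-(4-methylpent-3-en-1-yl)oxiran-2-yl]pent-2-en-1-yl acetate (cis-6,7-epoxide of a 2Z,6Z-farnesyl acetate) | CC(=O)OC/C=C(C)\CC[C@H]1O[C@@]1(C)CCC=C(C)C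
A5 | alternative 3 | 7-oxanorbornane with exo C3 formyl, endo C3 methyl and endo C2 pivaloyloxymethyl | CC(C)(C)C(=O)OC[C@H]1[C@](C)(C=O)[C@H]2CC[C@]1(C)O2
A6 | alternative 3 | 5-methoxy-2-methyloxolane carrying at C2 a 1-[(pivaloyloxy)methyl]-2-methyl-3-[(tert-butyldimethylsilyl)oxy]prop-2-enyl chain, C1 and C2 configured as in A5 (acetal epimers, enol ether E/Z) | CC(C)(C)C(=O)OC[C@@H](C(C)=CO[Si](C)(C)C(C)(C)C)[C@]1(C)CCC(OC)O1
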